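The cyclohexane ring is disconnected across two non-adjacent bonds, C5–C10 and C6–C7, back to an acyclic allyl vinyl ether (11) that carries the C8/C9 cis-diol as a dioxolane (from D-erythronolactone) and an isopropylidene terminus. On heating, a Claisen rearrangement forges C5–C10, the C10 quaternary centre with its vinyl group and a C6 aldehyde; in the same operation this aldehyde is captured by the C7=C11 alkene in a carbonyl-ene cyclisation that closes the ring at C6–C7. The step exploits the γ,δ-unsaturated carbonyl pattern O=C6–C5–C10–C1=C2 and the homoallylic alcohol pattern HO–C6–C7–C11=C13 of the carbocycle C5–C10.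

Key step: step 10

Remark on numbering: C5–C10 are the ring carbons; C1/C2 are the two-carbon group on C10 (vinyl, later oxirane) and C14 its methyl; C4, C15 (methylene) and C3 (CHO) are the group on C5; C11, C13 (methylene) and C12 (C=O) are the group on C7. β is the ring face of C14.

Remark on the chemistry (assumption): the acetal or lactol carbon C3 in 17–20, 22 and 23 and the lactol carbon C12 in 19 are carried as anomer mixtures, so their SMILES leave that one centre open. Compounds 24 and 25 are drawn as open γ-hydroxy enals, which may equilibrate with their lactols.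

Step 1
Reactants: 1 2,3-O-isopropylidene-D-erythronolactone
Product: 2 (4R,5R)-5-(hydroxymethyl)-N-methoxy-N,2,2-trimethyl-1,3-dioxolane-4-carboxamide
Conditions: MeNH(OMe)·HCl, AlMe3, CH2Cl2, 0 °C to rt; aqueous work-up
Reagents that add atoms: N,O-dimethylhydroxylamine hydrochloride, CNOC.Cl
Why: Weinreb aminolysis of the lactone by the aluminium amide formed in the flask should open the ring to the hydroxy amide without touching the two dioxolane stereocentres.

Step 2
Reactants: 2 (4R,5R)-5-(hydroxymethyl)-N-methoxy-N,2,2-trimethyl-1,3-dioxolane-4-carboxamide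
Product: 3 (4R,5S)-5-formyl-N-methoxy-N,2,2-trimethyl-1,3-dioxolane-4-carboxamide
Conditions: TEMPO (cat.), PhI(OAc)2, CH2Cl2, rt
Reagents that add atoms: none
Why: the oxoammonium (TEMPO) oxidation of the primary alcohol should stop at the aldehyde under non-basic conditions that leave the epimerisable α-alkoxy centre untouched.

Step 3
Reactants: 3 (4R,5S)-5-formyl-N-methoxy-N,2,2-trimethyl-1,3-dioxolane-4-carboxamide
Product: 4 (4R,5R)-N-methoxy-N,2,2-trimethyl-5-(2-methylprop-1-en-1-yl)-1,3-dioxolane-4-carboxamide
Conditions: isopropyltriphenylphosphonium iodide, n-BuLi, THF, −78 °C to 0 °C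
Reagents that add atoms: isopropyltriphenylphosphonium iodide, CC(C)[P+](c1ccccc1)(c1ccccc1)c1ccccc1.[I-]
Why: Wittig olefination with the non-stabilised ylide should take the aldehyde much faster than the Weinreb amide at low temperature, and the symmetrical alkene end raises no geometry question.

Step 4
Reactants: 4 (4R,5R)-N-methoxy-N,2,2-trimethyl-5-(2-methylprop-1-en-1-yl)-1,3-dioxolane-4-carboxamide
Product: 5 1-[(4R,5R)-2,2-dimethyl-5-(2-methylprop-1-en-1-yl)-1,3-dioxolan-4-yl]ethan-1-one
Conditions: MeMgBr, THF, −20 °C to 0 °C; cold NH4Cl quench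
Reagents that add atoms: methylmagnesium bromide, C[Mg]Br
Why: in this Weinreb ketone synthesis the chelated tetrahedral intermediate should prevent over-addition, and the cold quench protects the α-alkoxy ketone from epimerisation.

Step 5
Reactants: 5 1-[(4R,5R)-2,2-dimethyl-5-(2-methylprop-1-en-1-yl)-1,3-dioxolan-4-yl]ethan-1-one
Product: 6 ethyl (2E)-3-[(4S,5R)-2,2-dimethyl-5-(2-methylprop-1-en-1-yl)-1,3-dioxolan-4-yl]but-2-enoate
Conditions: Ph3P=CHCO2Et, toluene, 100 °C
Reagents that add atoms: ethyl (triphenylphosphoranylidene)acetate, CCOC(=O)C=P(c1ccccc1)(c1ccccc1)c1ccccc1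
Why: Wittig olefination of the activated α-alkoxy methyl ketone with the stabilised ylide under base-free conditions should give mainly the (E)-enoate (ester trans to the dioxolane), the minor (Z)-isomer being removed by chromatography.

Step 6
Reactants: 6 ethyl (2E)-3-[(4S,5R)-2,2-dimethyl-5-(2-methylprop-1-en-1-yl)-1,3-dioxolan-4-yl]but-2-enoate
Product: 7 (2E)-3-[(4S,5R)-2,2-dimethyl-5-(2-methylprop-1-en-1-yl)-1,3-dioxolan-4-yl]but-2-en-1-ol
Conditions: i-Bu2AlH, CH2Cl2, −78 °C
Reagents that add atoms: none
Why: 1,2-reduction of the enoate by the aluminium hydride should give the (E)-allylic alcohol with alkene geometry and dioxolane unchanged.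

Step 7
Reactants: 8 4,4-diethoxybut-1-yne
Product: 9 4,4-diethoxy-1-iodobut-1-yne
Conditions: N-iodosuccinimide, AgNO3 (cat.), acetone, rt
Reagents that add atoms: N-iodosuccinimide, O=C1CCC(=O)N1I
Why: silver-catalysed electrophilic iodination of the terminal alkyne C–H is a standard route to 1-iodoalkynes and is neutral enough for the acetal.

Step 8
Reactants: 9 4,4-diethoxy-1-iodobut-1-yne
Product: 10 (1Z)-4,4-diethoxy-1-iodobut-1-ene
Conditions: 2-nitrobenzenesulfonylhydrazide, Et3N, THF/i-PrOH, rt
Reagents that add atoms: none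
Why: diimide generated in the flask transfers two hydrogens syn to the iodoalkyne, which should give the (Z)-vinyl iodide without C–I hydrogenolysis.

Step 9
Reactants: 7 (2E)-3-[(4S,5R)-2,2-dimethyl-5-(2-methylprop-1-en-1-yl)-1,3-dioxolan-4-yl]but-2-en-1-ol, 10 (1Z)-4,4-diethoxy-1-iodobut-1-ene
Product: 11 (4S,5R)-4-[(2E)-4-{[(1Z)-4,4-diethoxybut-1-en-1-yl]oxy}but-2-en-2-yl]-2,2-dimethyl-5-(2-methylprop-1-en-1-yl)-1,3-dioxolane
Conditions: CuI (10 mol%), 3,4,7,8-tetramethyl-1,10-phenanthroline (20 mol%), Cs2CO3, toluene, 80 °C
Reagents that add atoms: none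
Why: copper-catalysed Ullmann-type C–O coupling of a primary allylic alcohol with a vinyl iodide should proceed with retention of the (Z)-geometry and below the temperature at which the ether rearranges.

Step 10
Reactants: 11 (4S,5R)-4-[(2E)-4-{[(1Z)-4,4-diethoxybut-1-en-1-yl]oxy}but-2-en-2-yl]-2,2-dimethyl-5-(2-methylprop-1-en-1-yl)-1,3-dioxolane
Product: 13 6α-alcohol (cyclohexanol acetonide), via Claisen aldehyde 12 (not isolated)
Conditions: mesitylene (0.02 M), BHT (cat.), base-washed sealed tube, 165 °C
Reagents that add atoms: none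
Why: A thermal [3,3] Claisen rearrangement of the allyl (Z)-alkenyl ether through a chair transition state should give aldehyde 12, whose formyl group then adds to the C7=C11 isopropylidene in a type 1 intramolecular carbonyl-ene reaction (closest known types: the citronellal-to-isopulegol cyclisation and tandem Claisen/ene sequences). The only ring closed is the cyclohexane, formed by 6-exo attack of C6 on C7 through a chair-like six-membered array, with hydrogen transfer from a C11 methyl group to oxygen leaving the isopropenyl group exocyclic. At C10 the new bond should form anti to the allylic C9–O bond with H9 turned toward the C10 methyl (A1,2 strain) and C8 inside, the arrangement favoured by the (E)-alkene, and C5 is fixed relative to C10 by the chair together with the (Z)-enol ether and (E)-allyl geometries. At C7 the isopropylidene sits equatorial in the chair that keeps the C5 chain and C8–O equatorial and the C10 methyl axial, placing the isopropenyl group trans to C8–O; at C6 an equatorial oxygen (6α) is expected, and this centre is reset in steps 11 and 12. The step needs the ene reaction to occur only at C7=C11 after the Claisen shift: the vinyl group formed at C10 has no allylic hydrogen, no 1,5-diene is present for a Cope shift, and the cis-dioxolane with the quaternary C10 pre-organises the chain for closure.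

Step 11
Reactants: 13 6α-alcohol (cyclohexanol acetonide)
Product: 14 6-ketone
Conditions: Dess–Martin periodinane, pyridine, CH2Cl2, 0 °C to rt
Reagents that add atoms: none
Why: Dess–Martin oxidation of the secondary alcohol should give the C6 ketone under buffered conditions that do not move the β,γ-alkene into conjugation, and any 6β-epimer formed in step 10 converges here.

Step 12
Reactants: 14 6-ketone
Product: 15 6β-alcohol
Conditions: LiBH(s-Bu)3, THF, −78 °C
Reagents that add atoms: none
Why: the bulky borohydride should attack the C6 ketone along the equatorial trajectory, because the axial face is blocked by the syn-axial C10 methyl, giving the axial 6β-alcohol (cis to C14) of the target.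

Step 13
Reactants: 15 6β-alcohol
Product: 16 6β,12-diol
Conditions: SeO2 (30 mol%), t-BuOOH, CH2Cl2, rt
Reagents that add atoms: tert-butyl hydroperoxide (oxygen source, relayed by catalytic SeO2), CC(C)(C)OO
Why: Riley allylic oxidation (ene reaction then [2,3]-shift) should hydroxylate the methyl group of the 1,1-disubstituted isopropenyl alkene, the C10 vinyl group having no allylic hydrogen.

Step 14
Reactants: 16 6β,12-diol
Product: 17 8α,9α,12-triol 3,6-cyclic methyl acetal
Conditions: camphorsulfonic acid (cat.), MeOH, rt to 40 °C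
Reagents that add atoms: methanol, CO
Why: acid-catalysed transacetalisation should remove the acetonide and let the 6β-hydroxyl capture the C3 oxocarbenium ion as a cis-fused 2-methoxytetrahydrofuran, which masks both the C6 hydroxyl and the C3 aldehyde for the next steps.

Step 15
Reactants: 17 8α,9α,12-triol 3,6-cyclic methyl acetal
Product: 20 9α-hydroxy 8,12-lactone, via hydroxy enal 18 (not isolated), via lactol 19 (not isolated)
Conditions: activated MnO2 (excess), CH2Cl2, rt
Reagents that add atoms: none
Why: MnO2 should oxidise only the allylic primary alcohol, and the enal is trapped by the equatorial 8α-hydroxyl as a lactol that is oxidised on to the trans-fused α-methylene-γ-butyrolactone, since the axial 9α-hydroxyl cannot reach C12 and O6 is tied up in the acetal.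

Step 16
Reactants: 20 9α-hydroxy 8,12-lactone, 21 (S)-2-methylbutanoic anhydride
Product: 22 9-O-[(S)-2-methylbutanoyl] lactone acetal
Conditions: DMAP, Et3N, CH2Cl2, rt to 40 °C
Reagents that add atoms: none
Why: DMAP-catalysed acylation of the only free hydroxyl (9α) should install the ester, and the anhydride avoids carbodiimide activation that could epimerise the α-centre of the acyl group.

Step 17
Reactants: 22 9-O-[(S)-2-methylbutanoyl] lactone acetal
Product: 23 3,6-lactol
Conditions: AcOH/THF/H2O (3:1:1), 45 °C
Reagents that add atoms: water, O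
Why: mild aqueous acid should hydrolyse the cyclic methyl acetal to the lactol (in equilibrium with the γ-hydroxy aldehyde) without cleaving the ester or the lactone.

Step 18
Reactants: 23 3,6-lactol
Product: 24 6β-hydroxy 3-enal with C10 vinyl group
Conditions: 37% aq. CH2O, pyrrolidine (10 mol%), propionic acid (10 mol%), i-PrOH, 45 °C
Reagents that add atoms: formaldehyde, C=O
Why: amine-catalysed Mannich condensation of the open-chain aldehyde with formaldehyde followed by loss of the amine should give the α-methylene aldehyde, the amine being kept catalytic and buffered so that its reversible addition to the α-methylene lactone does not accumulate.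

Step 19
Reactants: 24 6β-hydroxy 3-enal with C10 vinyl group
Product: 25 CNP0510523.1 (target)
Conditions: Ti(Oi-Pr)4 (10 mol%), chiral salalen ligand from cis-1,2-diaminocyclohexane (10 mol%, the enantiomer that gives (R)-1,2-epoxyalkanes from 1-alkenes), 30% aq. H2O2, CH2Cl2, rt
Reagents that add atoms: hydrogen peroxide, OO
Why: the electrophilic titanium–salalen peroxo catalyst epoxidises non-conjugated terminal alkenes under catalyst control and should leave the two electron-poor methylene groups untouched, delivering oxygen to the Si face of C1 of the vinyl group to give the (1R)-oxirane.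

Compound list
1 | 2,3-O-isopropylidene-D-erythronolactone | O=C1OC[C@H]2OC(C)(C)O[C@@H]12 | starting material
2 | (4R,5R)-5-(hydroxymethyl)-N-methoxy-N,2,2-trimethyl-1,3-dioxolane-4-carboxamide | CON(C)C(=O)[C@@H]1OC(C)(C)O[C@@H]1CO | intermediate
3 | (4R,5S)-5-formyl-N-methoxy-N,2,2-trimethyl-1,3-dioxolane-4-carboxamide | CON(C)C(=O)[C@@H]1OC(C)(C)O[C@@H]1C=O | intermediate
4 | (4R,5R)-N-methoxy-N,2,2-trimethyl-5-(2-methylprop-1-en-1-yl)-1,3-dioxolane-4-carboxamide | CON(C)C(=O)[C@@H]1OC(C)(C)O[C@@H]1C=C(C)C | intermediate
5 | 1-[(4R,5R)-2,2-dimethyl-5-(2-methylprop-1-en-1-yl)-1,3-dioxolan-4-yl]ethan-1-one | CC(=O)[C@@H]1OC(C)(C)O[C@@H]1C=C(C)C | intermediate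
6 | ethyl (2E)-3-[(4S,5R)-2,2-dimethyl-5-(2-methylprop-1-en-1-yl)-1,3-dioxolan-4-yl]but-2-enoate | CCOC(=O)/C=C(\C)[C@@H]1OC(C)(C)O[C@@H]1C=C(C)C | intermediate
7 | (2E)-3-[(4S,5R)-2,2-dimethyl-5-(2-methylprop-1-en-1-yl)-1,3-dioxolan-4-yl]but-2-en-1-ol | OC/C=C(\C)[C@@H]1OC(C)(C)O[C@@H]1C=C(C)C | intermediate
8 | 4,4-diethoxybut-1-yne | CCOC(CC#C)OCC | starting material
9 | 4,4-diethoxy-1-iodobut-1-yne | CCOC(CC#CI)OCC | intermediate
10 | (1Z)-4,4-diethoxy-1-iodobut-1-ene | CCOC(C/C=C\I)OCC | intermediate
11 | (4S,5R)-4-[(2E)-4-{[(1Z)-4,4-diethoxybut-1-en-1-yl]oxy}but-2-en-2-yl]-2,2-dimethyl-5-(2-methylprop-1-en-1-yl)-1,3-dioxolane | CCOC(C/C=C\OC/C=C(\C)[C@@H]1OC(C)(C)O[C@@H]1C=C(C)C)OCC | intermediate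
12 | Claisen aldehyde: (2S,3S)-2-(2,2-diethoxyethyl)-3-[(4S,5R)-2,2-dimethyl-5-(2-methylprop-1-en-1-yl)-1,3-dioxolan-4-yl]-3-methylpent-4-enal | O=C[C@@H](CC(OCC)OCC)[C@](C)(C=C)[C@@H]1OC(C)(C)O[C@@H]1C=C(C)C | intermediate (not isolated)
13 | 6α-alcohol (cyclohexanol acetonide): ring C5–C10 with 5β-(2,2-diethoxyethyl); 6α-OH; 7β-isopropenyl; 8α,9α-O-isopropylidene; 10β-methyl; 10α-vinyl | CC1(C)O[C@@H]2[C@@H](C(C)=C)[C@H](O)[C@@H](CC(OCC)OCC)[C@](C)(C=C)[C@@H]2O1 | intermediate
14 | 6-ketone: as 13 with C6=O | CC1(C)O[C@@H]2[C@@H](C(C)=C)C(=O)[C@@H](CC(OCC)OCC)[C@](C)(C=C)[C@@H]2O1 | intermediate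
15 | 6β-alcohol: as 13 with axial 6β-OH | CC1(C)O[C@@H]2[C@@H](C(C)=C)[C@@H](O)[C@@H](CC(OCC)OCC)[C@](C)(C=C)[C@@H]2O1 | intermediate
16 | 6β,12-diol: as 15 with 7β-(3-hydroxyprop-1-en-2-yl) | CC1(C)O[C@@H]2[C@@H](C(=C)CO)[C@@H](O)[C@@H](CC(OCC)OCC)[C@](C)(C=C)[C@@H]2O1 | intermediate
17 | 8α,9α,12-triol 3,6-cyclic methyl acetal: O6 and C3 joined in a cis-fused 2-methoxytetrahydrofuran; 8α-OH; 9α-OH; 7β-(3-hydroxyprop-1-en-2-yl); 10β-methyl; 10α-vinyl | O[C@@H]1[C@@H](C(=C)CO)[C@H]2OC(OC)C[C@H]2[C@](C)(C=C)[C@@H]1O | intermediate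
18 | hydroxy enal: as 17 with 7β-(3-oxoprop-1-en-2-yl) | O[C@@H]1[C@@H](C(=C)C=O)[C@H]2OC(OC)C[C@H]2[C@](C)(C=C)[C@@H]1O | intermediate (not isolated)
19 | lactol: 8,12-hemiacetal of 18 (trans-fused 2-hydroxy-3-methylenetetrahydrofuran) | C=C1C(O)O[C@@H]2[C@@H]1[C@H]3OC(OC)C[C@H]3[C@](C)(C=C)[C@@H]2O | intermediate (not isolated)
20 | 9α-hydroxy 8,12-lactone: trans-fused α-methylene-γ-butyrolactone (C7β/O8α); 9α-OH; 3,6-cyclic methyl acetal; 10β-methyl; 10α-vinyl | C=C1C(=O)O[C@@H]2[C@@H]1[C@H]3OC(OC)C[C@H]3[C@](C)(C=C)[C@@H]2O | intermediate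
21 | (S)-2-methylbutanoic anhydride | CC[C@H](C)C(=O)OC(=O)[C@@H](C)CC | starting material
22 | 9-O-[(S)-2-methylbutanoyl] lactone acetal: 20 acylated at O9 | C=C1C(=O)O[C@@H]2[C@@H]1[C@H]3OC(OC)C[C@H]3[C@](C)(C=C)[C@@H]2OC(=O)[C@@H](C)CC | intermediate
23 | 3,6-lactol: 22 with OH in place of OMe at C3 | C=C1C(=O)O[C@@H]2[C@@H]1[C@H]3OC(O)C[C@H]3[C@](C)(C=C)[C@@H]2OC(=O)[C@@H](C)CC | intermediate
24 | 6β-hydroxy 3-enal with C10 vinyl group: the target with CH=CH2 in place of the oxirane | C=C1C(=O)O[C@@H]2[C@@H]1[C@@H](O)[C@@H](C(=C)C=O)[C@](C)(C=C)[C@@H]2OC(=O)[C@@H](C)CC | intermediate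
25 | CNP0510523.1 | C=C1C(=O)O[C@@H]2[C@@H]1[C@@H](O)[C@@H](C(=C)C=O)[C@](C)([C@@H]1CO1)[C@@H]2OC(=O)[C@@H](C)CC | target

Total step count: 19. Longest linear sequence: 17 steps (steps 1–6 and 9–19); steps 7–8 make the vinyl iodide in a side branch.

Steps most likely to fail

Step 10: after the Claisen shift, thermal ring closure may be slower than decomposition or epimerisation of the α-branched aldehyde, and the facial selectivity of the Claisen shift at C10 may be incomplete. Fallback: setting out from 11, only the Claisen rearrangement is run at about 120 °C and the Claisen aldehyde 12 is isolated (C10 epimers can be separated at this point). The ring is then closed at −78 °C by a Me2AlCl-promoted carbonyl-ene (Prins-type) reaction in CH2Cl2, which comes back to the route at 13. This fallback makes no new compound (F0).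

Step 19: facial discrimination at the hindered vinyl group may be poor if the catalyst has to work against the conformational bias of the substrate. Fallback: setting out from 24, unselective epoxidation with dimethyldioxirane in acetone should give 25 together with its C1 epimer, the (1S)-epoxide F1. Hydrolytic kinetic resolution with water and the enantiomer of the chiral (salen)Co(OAc) complex (trivalent cobalt) that hydrolyses (S)-configured terminal epoxides should then open F1 to the (1S)-1,2-diol F2, which is removed by chromatography, leaving 25.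

Step 13: the allylic oxidation may stall at low conversion or run on to the enal. Fallback: setting out from 15, a Schenck ene reaction with singlet oxygen (O2, light, tetraphenylporphyrin, CH2Cl2, 0 °C) should take a hydrogen from the isopropenyl methyl group, the C7–H lying in the alkene plane and the vinyl group being inert, to give the allylic 12-hydroperoxide F3. Reduction with PPh3 comes back to the route at 16.

Further compounds
F0 | step 10 | none | none
F1 | step 19 | (1S)-epoxide, C1 epimer of 25 | C=C1C(=O)O[C@@H]2[C@@H]1[C@@H](O)[C@@H](C(=C)C=O)[C@](C)([C@H]1CO1)[C@@H]2OC(=O)[C@@H](C)CC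
F2 | step 19 | (1S)-1,2-diol from hydrolysis of F1 | C=C1C(=O)O[C@@H]2[C@@H]1[C@@H](O)[C@@H](C(=C)C=O)[C@](C)([C@H](O)CO)[C@@H]2OC(=O)[C@@H](C)CC
F3 | step 13 | allylic 12-hydroperoxide of 15 | CC1(C)O[C@@H]2[C@@H](C(=C)COO)[C@@H](O)[C@@H](CC(OCC)OCC)[C@](C)(C=C)[C@@H]2O1
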